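The target is disconnected at the bridging CH2 into propionyl- and butyrylfilicinic acid, and both are traced to filicinic acid. The key step exploits the substitution pattern of the propionyl-bearing ring (and its butyryl twin): a C(CH3)2 carbon between two oxygenated carbons, a third oxygenated carbon opposite and CH in between, which maps onto dimethylketene plus two ynol ether units. The six-membered ring is therefore grown from a four-membered one: 3-ethoxy-4,4-dimethylcyclobutenone and ethoxyacetylene undergo a thermal cascade (4π opening, [2+2], 4π opening, 6π closure) that inserts two carbons and delivers the complete 3,5-dioxygenated 6,6-dimethylcyclohexadienone. Hydrolysis, C-acylation and a Mannich-based methylene coupling finish the route.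

Key step: step 2

Remark: the target has no stereocenter; its enolised triketone rings are written in the tautomeric form of the target SMILES, and the tautomers interconvert freely. Filicinic acid 9 is made once and divided between steps 4 and 5.

Step 1
Reactants: 1 isobutyryl chloride; 2 ethoxyacetylene
Product: 4 3-ethoxy-4,4-dimethylcyclobut-2-en-1-one, via dimethylketene 3 (not isolated)
Conditions: Et3N, Et2O, 0 °C to rt
Reagents that add atoms: ethoxyacetylene (CCOC#C)
Why: Et3N dehydrochlorinates 1 to dimethylketene, whose carbonyl carbon is attacked by the nucleophilic terminal carbon of the ynol ether in a regioselective ketene–alkyne [2+2] cycloaddition that places the ethoxy group at C3, next to the C(CH3)2 carbon.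

Step 2
Reactants: 4 3-ethoxy-4,4-dimethylcyclobut-2-en-1-one; 2 ethoxyacetylene
Product: 8 3,5-diethoxy-6,6-dimethylcyclohexa-2,4-dien-1-one, via vinylketene 5 (not isolated), via 4-alkenylcyclobutenone 6 (not isolated), via dienylketene 7 (not isolated)
Conditions: ethoxyacetylene (3 equiv), toluene, 85 °C, sealed tube
Reagents that add atoms: ethoxyacetylene (CCOC#C)
Why: Heating opens 4 by reversible 4π-electrocyclic cleavage of the C1–C4 bond to vinylketene 5, whose ketene C=C adds ethoxyacetylene in a [2+2] cycloaddition (unsubstituted alkyne carbon to the ketene carbonyl carbon) to give 6; a second 4π opening gives dienylketene 7, which closes by thermally allowed disrotatory 6π-electrocyclization between the ketene carbon and the C(CH3)2 terminus. The closest known reaction type is the Danheiser cyclobutenone–alkyne benzannulation in its 4,4-disubstituted variant, which stops at the 2,4-cyclohexadienone because the quaternary carbon cannot tautomerise to a phenol. The four-membered ring of 6 is closed by [2+2] cycloaddition and the six-membered ring by 6π-electrocyclic closure, so the four ring carbons of 4 and the two alkyne carbons become the six ring carbons of 8. No stereocenter remains in 8, because the single stereocenter of 6 is racemic and is lost on ring opening. The step needs [2+2] regioselectivity, which the polarization of the ynol ether secures, and an inward-turned alkenyl group in 7, which the reversibility of the ring opening secures by funnelling both rotation modes through the irreversible 6π closure. The excess of ethoxyacetylene is meant to outrun ketene dimerization and a 1,5-hydrogen shift in 5, and the temperature is kept below that at which ethoxyacetylene loses ethylene.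

Step 3
Reactants: 8 3,5-diethoxy-6,6-dimethylcyclohexa-2,4-dien-1-one
Product: 9 filicinic acid (3,5-dihydroxy-4,4-dimethylcyclohexa-2,5-dien-1-one)
Conditions: 1 M HCl, THF, 40 °C
Reagents that add atoms: water (O)
Why: Both ethoxy groups are vinylogous ester enol ethers of the dienone carbonyl and should be cleaved by acid-catalysed addition–elimination of water (enol ether hydrolysis), leaving the stable enolised triketone.

Step 4
Reactants: 9 filicinic acid; 10 propionyl chloride
Product: 11 propionylfilicinic acid (3,5-dihydroxy-4,4-dimethyl-2-propanoylcyclohexa-2,5-dien-1-one)
Conditions: propionyl chloride (1 equiv), AlCl3 (3 equiv), PhNO2, rt; then ice/HCl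
Reagents that add atoms: propionyl chloride (CCC(=O)Cl)
Why: Friedel–Crafts C-acylation of the enolic ring CH flanked by two oxygenated carbons, the classical entry to acylfilicinic acids; the chelated acyl group deactivates the ring, so one equivalent of acid chloride should stop at monoacylation.

Step 5
Reactants: 9 filicinic acid; 12 butyryl chloride
Product: 13 butyrylfilicinic acid (2-butanoyl-3,5-dihydroxy-4,4-dimethylcyclohexa-2,5-dien-1-one)
Conditions: butyryl chloride (1 equiv), AlCl3 (3 equiv), PhNO2, rt; then ice/HCl
Reagents that add atoms: butyryl chloride (CCCC(=O)Cl)
Why: The same Friedel–Crafts C-acylation as in step 4, on the second portion of 9.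

Step 6
Reactants: 13 butyrylfilicinic acid; 14 formaldehyde; 15 dimethylamine
Product: 16 2-butanoyl-6-[(dimethylamino)methyl]-3,5-dihydroxy-4,4-dimethylcyclohexa-2,5-dien-1-one
Conditions: 37% aq CH2O premixed with 40% aq Me2NH (excess), EtOH, 0 °C to rt
Reagents that add atoms: formaldehyde (C=O), dimethylamine (CNC)
Why: Mannich reaction at C6, the only remaining ring CH of 13; excess amine premixed with formaldehyde should favour the aminomethyl compound, collected as its inner salt, over the methylene-bis compound.

Step 7
Reactants: 16 Mannich base of butyrylfilicinic acid; 11 propionylfilicinic acid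
Product: 18 target, 2-butanoyl-6-[(2,4-dihydroxy-3,3-dimethyl-6-oxo-5-propanoylcyclohexa-1,4-dien-1-yl)methyl]-3,5-dihydroxy-4,4-dimethylcyclohexa-2,5-dien-1-one, via methylidene triketone 17 (not isolated)
Conditions: 1,4-dioxane, 80 °C, slow N2 stream; then 1 M HCl wash
Reagents that add atoms: none
Why: On heating, 16 should lose dimethylamine (E1cB elimination of the Mannich base) to the quinone-methide-like methylidene triketone 17, which is captured at carbon by the enolic CH of 11 in a Michael addition, forming the unsymmetrical methylene bridge without free formaldehyde.

Compound list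
1 | isobutyryl chloride | CC(C)C(=O)Cl | starting material
2 | ethoxyacetylene (ethoxyethyne) | CCOC#C | starting material
3 | dimethylketene | CC(C)=C=O | intermediate (not isolated)
4 | 3-ethoxy-4,4-dimethylcyclobut-2-en-1-one | CCOC1=CC(=O)C1(C)C | intermediate
5 | vinylketene, 3-ethoxy-4-methylpenta-1,3-dien-1-one | CCOC(C=C=O)=C(C)C | intermediate (not isolated)
6 | 3-ethoxy-4-(1-ethoxy-2-methylprop-1-en-1-yl)cyclobut-2-en-1-one (racemic) | CCOC1=CC(=O)C1C(OCC)=C(C)C | intermediate (not isolated)
7 | dienylketene, (3E)-3,5-diethoxy-6-methylhepta-1,3,5-trien-1-one | O=C=C/C(OCC)=C\C(OCC)=C(C)C | intermediate (not isolated)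
8 | 3,5-diethoxy-6,6-dimethylcyclohexa-2,4-dien-1-one | CCOC1=CC(OCC)=CC(=O)C1(C)C | intermediate
9 | filicinic acid, 3,5-dihydroxy-4,4-dimethylcyclohexa-2,5-dien-1-one | CC1(C)C(O)=CC(=O)C=C1O | intermediate
10 | propionyl chloride | CCC(=O)Cl | starting material
11 | propionylfilicinic acid, 3,5-dihydroxy-4,4-dimethyl-2-propanoylcyclohexa-2,5-dien-1-one | CCC(=O)C1=C(O)C(C)(C)C(O)=CC1=O | intermediate
12 | butyryl chloride | CCCC(=O)Cl | starting material
13 | butyrylfilicinic acid, 2-butanoyl-3,5-dihydroxy-4,4-dimethylcyclohexa-2,5-dien-1-one | CCCC(=O)C1=C(O)C(C)(C)C(O)=CC1=O | intermediate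
14 | formaldehyde | C=O | starting material
15 | dimethylamine | CNC | starting material
16 | 2-butanoyl-6-[(dimethylamino)methyl]-3,5-dihydroxy-4,4-dimethylcyclohexa-2,5-dien-1-one | CCCC(=O)C1=C(O)C(C)(C)C(O)=C(CN(C)C)C1=O | intermediate
17 | 2-butanoyl-3-hydroxy-4,4-dimethyl-6-methylidenecyclohex-2-ene-1,5-dione | CCCC(=O)C1=C(O)C(C)(C)C(=O)C(=C)C1=O | intermediate (not isolated)
18 | 2-butanoyl-6-[(2,4-dihydroxy-3,3-dimethyl-6-oxo-5-propanoylcyclohexa-1,4-dien-1-yl)methyl]-3,5-dihydroxy-4,4-dimethylcyclohexa-2,5-dien-1-one | CCCC(=O)C1=C(O)C(C)(C)C(O)=C(CC2=C(O)C(C)(C)C(O)=C(C(=O)CC)C2=O)C1=O | target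

Total step count: 7. Longest linear sequence: 6 steps (steps 1, 2, 3, 5, 6, 7).

Steps most likely to fail

Step 2. The donor-stabilised cyclobutenone 4 may open more slowly than ethoxyacetylene fragments by retro-ene loss of ethylene, and the vinylketene may drain away through a 1,5-hydrogen shift from one of its methyl groups. The fallback sets out from 4 and replaces the ynol ether by the thermally robust ketene diethyl acetal (1,1-diethoxyethene, C=C(OCC)OCC) in toluene at 110 °C. [2+2] cycloaddition of vinylketene 5 to this electron-rich alkene should give 3,3-diethoxy-2-(1-ethoxy-2-methylprop-1-en-1-yl)cyclobutan-1-one F1. On further heating F1 should lose ethanol to give 6, which passes through the same ring opening and 6π closure and comes back to the route at 8.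

Step 7. The Michael addition may be reversible at the reaction temperature, so that cleavage of the bridge and recombination exchange the two halves and lead to the symmetrical bis-butyryl and bis-propionyl dimers. The fallback sets out from 16: N-methylation with MeI in acetone gives 1-(3-butanoyl-4,6-dihydroxy-5,5-dimethyl-2-oxocyclohexa-3,6-dien-1-yl)-N,N,N-trimethylmethanaminium iodide F2. With 11 and NaHCO3 in aqueous methanol at 0 °C, F2 should release trimethylamine and form 17 far below the temperature of the exchange, and capture by 11 comes back to the route at 18.

Step 6. The Mannich base may lose amine while free 13 is still present, which would lead to self-capture and the symmetrical bis-butyryl dimer. The fallback sets out from 13 and prepares no aminomethyl compound: equimolar 13 and 11 are condensed directly with aqueous formaldehyde in dilute NaOH/EtOH and then acidified, and the mixed dimer is separated from the two symmetrical dimers by reversed-phase preparative chromatography. This replaces steps 6 and 7, comes back to the route at 18 and makes no new compound (F0).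

Further compounds
F1 | step 2 | 3,3-diethoxy-2-(1-ethoxy-2-methylprop-1-en-1-yl)cyclobutan-1-one (racemic) | CCOC(=C(C)C)C1C(=O)CC1(OCC)OCC
F2 | step 7 | 1-(3-butanoyl-4,6-dihydroxy-5,5-dimethyl-2-oxocyclohexa-3,6-dien-1-yl)-N,N,N-trimethylmethanaminium iodide | CCCC(=O)C1=C(O)C(C)(C)C(O)=C(C[N+](C)(C)C)C1=O.[I-]
F0 | step 6 | none | none
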